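**Retrosynthetic overview**
- The C3 ester is made last by acylation with (2E,4E)-octa-2,4-dienoic acid (from hex-2-enal and malonic acid); N-Boc and the C5′ silyl ether are then removed.
- C2–CH3 comes from MeMgBr opening of an N-Boc lactam followed by N-acyliminium reduction (2,3-cis, 2,8a-trans); C3–O comes from hydroxylation of the lactam enolate.
- The piperidine ring is formed second, by lactamisation (N1–C2) after auxiliary-controlled amination at C8a; C4a and C5 are then set by hydrogenation of the C4a=C5 alkene.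
- C5–C1′ is made by B-alkyl Suzuki coupling of an enol triflate with the side-chain borane (from (R)-2-propyloxirane and allylmagnesium bromide).
- C4–C4a is made first, by intermolecular Michael addition of cyclohexane-1,3-dione (the carbocycle, present from the start) to ethyl acrylate.

Assumption: decahydroquinoline numbering (N1, C2 to C8a; side chain C1′ to C8′) is used for all intermediates, and commercial (R)-2-propyloxirane is taken as enantiopure.

**Route**

Step 1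
Reactants: 1 (R)-2-propyloxirane; 2 allylmagnesium bromide
Product: 3 (5R)-oct-1-en-5-ol
Conditions: CuI (10 mol%), THF, −30 °C to 0 °C; then 1 M HCl
Reagents that add atoms: none
Why: Copper-catalysed Grignard opening of the terminal epoxide at its CH2 carbon (SN2) does not touch the carbinol centre, so the (R) centre of 1 becomes C5′ (R).

Step 2
Reactants: 3 (5R)-oct-1-en-5-ol
Product: 4 triisopropyl{[(5R)-oct-1-en-5-yl]oxy}silane
Conditions: TIPSOTf, 2,6-lutidine, CH2Cl2, 0 °C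
Reagents that add atoms: triisopropylsilyl trifluoromethanesulfonate (TIPSOTf), CC(C)[Si](C(C)C)(C(C)C)OS(=O)(=O)C(F)(F)F
Why: Silylation of the secondary alcohol gives an ether with no arene that survives base, hydride, Grignard reagent and hydrogenation.

Step 3
Reactants: 5 cyclohexane-1,3-dione; 6 ethyl acrylate
Product: 7 ethyl 3-(2,6-dioxocyclohexyl)propanoate
Conditions: NaOEt (0.1 equiv), EtOH, reflux
Reagents that add atoms: none
Why: Intermolecular Michael addition of the stabilised dione enolate to the acrylate forms the C4–C4a bond and joins the carbocycle to the C2–C4 unit; no stereocentre is formed.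

Step 4
Reactants: 7 ethyl 3-(2,6-dioxocyclohexyl)propanoate
Product: 8 ethyl 3-[6-oxo-2-(trifluoromethylsulfonyloxy)cyclohex-1-en-1-yl]propanoate
Conditions: Tf2O, pyridine, CH2Cl2, −78 °C to 0 °C
Reagents that add atoms: trifluoromethanesulfonic anhydride (Tf2O), O=S(=O)(OS(=O)(=O)C(F)(F)F)C(F)(F)F
Why: O-sulfonylation of the enolised, symmetrical 1,3-dione gives a single vinylogous acyl triflate.

Step 5
Reactants: 4 triisopropyl{[(5R)-oct-1-en-5-yl]oxy}silane; 8 ethyl 3-[6-oxo-2-(trifluoromethylsulfonyloxy)cyclohex-1-en-1-yl]propanoate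
Product: 10 ethyl 3-{6-oxo-2-[(5R)-5-(triisopropylsilyloxy)octyl]cyclohex-1-en-1-yl}propanoate, via alkylborane 9 (not isolated)
Conditions: 9-BBN-H, THF, 0 °C to rt; then 8, PdCl2(dppf) (5 mol%), K3PO4 (3 M aq.), DMF, 50 °C
Reagents that add atoms: none
Why: Anti-Markovnikov hydroboration followed by B-alkyl Suzuki–Miyaura coupling with the activated enol triflate forms C5–C1′ without touching C5′.

Step 6
Reactants: 10 ethyl 3-{6-oxo-2-[(5R)-5-(triisopropylsilyloxy)octyl]cyclohex-1-en-1-yl}propanoate; 11 (R)-2-methylpropane-2-sulfinamide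
Product: 12 ethyl 3-{(6E)-6-{[(R)-tert-butylsulfinyl]imino}-2-[(5R)-5-(triisopropylsilyloxy)octyl]cyclohex-1-en-1-yl}propanoate
Conditions: Ti(OEt)4 (3 equiv), THF, 70 °C
Reagents that add atoms: none
Why: Titanium-mediated Ellman condensation gives the N-sulfinyl ketimine with the sulfinyl group anti to the substituted alkenyl carbon, and the ethyl ester is unaffected by the ethoxide ligand.

Step 7
Reactants: 12 ethyl 3-{(6E)-6-{[(R)-tert-butylsulfinyl]imino}-2-[(5R)-5-(triisopropylsilyloxy)octyl]cyclohex-1-en-1-yl}propanoate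
Product: 13 ethyl 3-{(6R)-6-{[(R)-tert-butylsulfinyl]amino}-2-[(5R)-5-(triisopropylsilyloxy)octyl]cyclohex-1-en-1-yl}propanoate
Conditions: NaBH4, THF–H2O (98:2), −50 °C
Reagents that add atoms: none
Why: Diastereoselective Ellman reduction (1,2-hydride delivery through the sulfinyl-coordinated chair transition state, alkenyl as the large group) sets C8a as (R), and the minor sulfinamide diastereomer is removed by chromatography.

Step 8
Reactants: 13 ethyl 3-{(6R)-6-{[(R)-tert-butylsulfinyl]amino}-2-[(5R)-5-(triisopropylsilyloxy)octyl]cyclohex-1-en-1-yl}propanoate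
Product: 15 (8aR)-5-[(5R)-5-(triisopropylsilyloxy)octyl]-3,4,6,7,8,8a-hexahydroquinolin-2(1H)-one, via amine hydrochloride 14 (not isolated)
Conditions: HCl (4 M in dioxane), EtOH, 0 °C; evaporate; then Et3N, toluene, 90 °C
Reagents that add atoms: none
Why: Acidic ethanolysis removes the sulfinyl auxiliary and the freed allylic amine closes the six-membered lactam (N1–C2) onto the ester, leaving C8a untouched.

Step 9
Reactants: 15 (8aR)-5-[(5R)-5-(triisopropylsilyloxy)octyl]-3,4,6,7,8,8a-hexahydroquinolin-2(1H)-one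
Product: 16 (4aS,5S,8aR)-5-[(5R)-5-(triisopropylsilyloxy)octyl]octahydroquinolin-2(1H)-one
Conditions: H2 (50 bar), PtO2, AcOH, rt
Reagents that add atoms: none
Why: Heterogeneous syn-hydrogenation of the tetrasubstituted C4a=C5 alkene takes place on the face of the pseudoaxial H8a, opposite the puckered lactam nitrogen, so H4a, H5 and H8a end up all cis (cis ring fusion, 4aS,5S).

Step 10
Reactants: 16 (4aS,5S,8aR)-5-[(5R)-5-(triisopropylsilyloxy)octyl]octahydroquinolin-2(1H)-one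
Product: 17 tert-butyl (4aS,5S,8aR)-2-oxo-5-[(5R)-5-(triisopropylsilyloxy)octyl]octahydroquinoline-1(2H)-carboxylate
Conditions: Boc2O, DMAP, Et3N, CH2Cl2, rt
Reagents that add atoms: di-tert-butyl dicarbonate (Boc2O), CC(C)(C)OC(=O)OC(=O)OC(C)(C)C
Why: DMAP-catalysed N-acylation activates the lactam for enolisation and Grignard addition and provides the A(1,3) strain that holds C8 axial in the later steps.

Step 11
Reactants: 17 tert-butyl (4aS,5S,8aR)-2-oxo-5-[(5R)-5-(triisopropylsilyloxy)octyl]octahydroquinoline-1(2H)-carboxylate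
Product: 19 tert-butyl (3R,4aS,5S,8aR)-3-hydroxy-2-oxo-5-[(5R)-5-(triisopropylsilyloxy)octyl]octahydroquinoline-1(2H)-carboxylate, via sodium enolate 18 (not isolated)
Conditions: NaN(SiMe3)2, THF, −78 °C; then 2-(benzenesulfonyl)-3-phenyloxaziridine, −78 °C; AcOH quench
Reagents that add atoms: 2-(benzenesulfonyl)-3-phenyloxaziridine (Davis oxaziridine), O=S(=O)(N1OC1c1ccccc1)c1ccccc1
Why: Davis enolate hydroxylation occurs by axial attack on the convex face of the cis-fused lactam enolate (syn to H4a and H8a), giving the axial (3R) alcohol.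

Step 12
Reactants: 19 tert-butyl (3R,4aS,5S,8aR)-3-hydroxy-2-oxo-5-[(5R)-5-(triisopropylsilyloxy)octyl]octahydroquinoline-1(2H)-carboxylate
Product: 20 tert-butyl (3R,4aS,5S,8aR)-2-oxo-3-(triethylsilyloxy)-5-[(5R)-5-(triisopropylsilyloxy)octyl]octahydroquinoline-1(2H)-carboxylate
Conditions: Et3SiCl, imidazole, DMF, 0 °C to rt
Reagents that add atoms: chlorotriethylsilane (Et3SiCl), CC[Si](Cl)(CC)CC
Why: Silylation under non-basic conditions masks the hydroxyl without N-to-O Boc migration and gives a silyl ether that can later be cleaved in the presence of the triisopropylsilyl ether.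

Step 13
Reactants: 20 tert-butyl (3R,4aS,5S,8aR)-2-oxo-3-(triethylsilyloxy)-5-[(5R)-5-(triisopropylsilyloxy)octyl]octahydroquinoline-1(2H)-carboxylate
Product: 21 tert-butyl N-{(1R,2S,3S)-2-[(2R)-3-oxo-2-(triethylsilyloxy)butyl]-3-[(5R)-5-(triisopropylsilyloxy)octyl]cyclohexyl}carbamate
Conditions: MeMgBr, THF, −78 °C; AcOH quench at −78 °C
Reagents that add atoms: methylmagnesium bromide, C[Mg]Br
Why: Grignard addition to the activated N-Boc lactam carbonyl gives, after ring opening on work-up, the methyl ketone without over-addition, and the cold quench protects the C3 centre.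

Step 14
Reactants: 21 tert-butyl N-{(1R,2S,3S)-2-[(2R)-3-oxo-2-(triethylsilyloxy)butyl]-3-[(5R)-5-(triisopropylsilyloxy)octyl]cyclohexyl}carbamate
Product: 23 tert-butyl (2R,3R,4aS,5S,8aR)-2-methyl-3-(triethylsilyloxy)-5-[(5R)-5-(triisopropylsilyloxy)octyl]octahydroquinoline-1(2H)-carboxylate, via N-acyliminium ion 22 (not isolated)
Conditions: Et3SiH, BF3·OEt2, CH2Cl2, −78 °C
Reagents that add atoms: none
Why: In this N-acyliminium ion reduction A(1,3) strain with the Boc group holds C8 axial and A(1,2) strain holds the C3 silyloxy group pseudoaxial on the other face, so hydride adds axially anti to C3–O and syn to C8, giving the 2,3-cis, 2,8a-trans piperidine (2R).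

Step 15
Reactants: 23 tert-butyl (2R,3R,4aS,5S,8aR)-2-methyl-3-(triethylsilyloxy)-5-[(5R)-5-(triisopropylsilyloxy)octyl]octahydroquinoline-1(2H)-carboxylate
Product: 24 tert-butyl (2R,3R,4aS,5S,8aR)-3-hydroxy-2-methyl-5-[(5R)-5-(triisopropylsilyloxy)octyl]octahydroquinoline-1(2H)-carboxylate
Conditions: PPTS (cat.), MeOH, rt
Reagents that add atoms: none
Why: Acid-catalysed methanolysis cleaves the labile triethylsilyl ether selectively, while the triisopropylsilyl ether and the Boc group stay.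

Step 16
Reactants: 25 (E)-hex-2-enal; 26 malonic acid
Product: 27 (2E,4E)-octa-2,4-dienoic acid
Conditions: pyridine, piperidine (cat.), 90 °C
Reagents that add atoms: none
Why: Knoevenagel–Doebner condensation with decarboxylation gives the thermodynamically favoured (2E,4E)-dienoic acid.

Step 17
Reactants: 24 tert-butyl (2R,3R,4aS,5S,8aR)-3-hydroxy-2-methyl-5-[(5R)-5-(triisopropylsilyloxy)octyl]octahydroquinoline-1(2H)-carboxylate; 27 (2E,4E)-octa-2,4-dienoic acid
Product: 29 tert-butyl (2R,3R,4aS,5S,8aR)-2-methyl-3-[(2E,4E)-octa-2,4-dienoyloxy]-5-[(5R)-5-(triisopropylsilyloxy)octyl]octahydroquinoline-1(2H)-carboxylate, via mixed anhydride 28 (not isolated)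
Conditions: 27, 2,4,6-trichlorobenzoyl chloride, Et3N, THF, rt; then 24, DMAP, toluene, 40 °C
Reagents that add atoms: none
Why: In this Yamaguchi esterification DMAP attacks the unhindered dienoyl carbonyl of the mixed anhydride and acylates the hindered axial C3 hydroxyl with retention at C3 and without alkene isomerisation.

Step 18
Reactants: 29 tert-butyl (2R,3R,4aS,5S,8aR)-2-methyl-3-[(2E,4E)-octa-2,4-dienoyloxy]-5-[(5R)-5-(triisopropylsilyloxy)octyl]octahydroquinoline-1(2H)-carboxylate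
Product: 30 tert-butyl (2R,3R,4aS,5S,8aR)-5-[(5R)-5-hydroxyoctyl]-2-methyl-3-[(2E,4E)-octa-2,4-dienoyloxy]octahydroquinoline-1(2H)-carboxylate
Conditions: HF·pyridine, THF–pyridine, 0 °C to rt
Reagents that add atoms: none
Why: Fluoride-driven Si–O cleavage frees the C5′ hydroxyl under buffered conditions that leave the dienoate ester and the Boc group intact.

Step 19
Reactants: 30 tert-butyl (2R,3R,4aS,5S,8aR)-5-[(5R)-5-hydroxyoctyl]-2-methyl-3-[(2E,4E)-octa-2,4-dienoyloxy]octahydroquinoline-1(2H)-carboxylate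
Product: 31 (2R,3R,4aS,5S,8aR)-5-[(5R)-5-hydroxyoctyl]-2-methyldecahydroquinolin-3-yl (2E,4E)-octa-2,4-dienoate
Conditions: TFA, CH2Cl2, 0 °C; then cold aq. NaHCO3
Reagents that add atoms: none
Why: Acidolysis of the Boc carbamate (loss of isobutene and CO2) frees the secondary amine, and a cold, weakly basic work-up avoids O-to-N acyl migration.

**Compound list**

1 | (R)-2-propyloxirane | CCC[C@@H]1CO1 | starting material
2 | allylmagnesium bromide | C=CC[Mg]Br | starting material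
3 | (5R)-oct-1-en-5-ol | C=CCC[C@H](O)CCC | intermediate
4 | triisopropyl{[(5R)-oct-1-en-5-yl]oxy}silane | C=CCC[C@H](O[Si](C(C)C)(C(C)C)C(C)C)CCC | intermediate
5 | cyclohexane-1,3-dione | O=C1CCCC(=O)C1 | starting material
6 | ethyl acrylate | C=CC(=O)OCC | starting material
7 | ethyl 3-(2,6-dioxocyclohexyl)propanoate | CCOC(=O)CCC1C(=O)CCCC1=O | intermediate
8 | ethyl 3-[6-oxo-2-(trifluoromethylsulfonyloxy)cyclohex-1-en-1-yl]propanoate | CCOC(=O)CCC1=C(OS(=O)(=O)C(F)(F)F)CCCC1=O | intermediate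
9 | 9-[(5R)-5-(triisopropylsilyloxy)octyl]-9-borabicyclo[3.3.1]nonane | B1(CCCC[C@H](O[Si](C(C)C)(C(C)C)C(C)C)CCC)C2CCCC1CCC2 | intermediate
10 | ethyl 3-{6-oxo-2-[(5R)-5-(triisopropylsilyloxy)octyl]cyclohex-1-en-1-yl}propanoate | CCOC(=O)CCC1=C(CCCC[C@H](O[Si](C(C)C)(C(C)C)C(C)C)CCC)CCCC1=O | intermediate
11 | (R)-2-methylpropane-2-sulfinamide | CC(C)(C)[S@@](=O)N | starting material
12 | ethyl 3-{(6E)-6-{[(R)-tert-butylsulfinyl]imino}-2-[(5R)-5-(triisopropylsilyloxy)octyl]cyclohex-1-en-1-yl}propanoate | CC(C)(C)[S@@](=O)/N=C1\CCCC(CCCC[C@H](O[Si](C(C)C)(C(C)C)C(C)C)CCC)=C1CCC(=O)OCC | intermediate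
13 | ethyl 3-{(6R)-6-{[(R)-tert-butylsulfinyl]amino}-2-[(5R)-5-(triisopropylsilyloxy)octyl]cyclohex-1-en-1-yl}propanoate | CC(C)(C)[S@@](=O)N[C@@H]1CCCC(CCCC[C@H](O[Si](C(C)C)(C(C)C)C(C)C)CCC)=C1CCC(=O)OCC | intermediate
14 | ethyl 3-{(6R)-6-amino-2-[(5R)-5-(triisopropylsilyloxy)octyl]cyclohex-1-en-1-yl}propanoate hydrochloride | Cl.N[C@@H]1CCCC(CCCC[C@H](O[Si](C(C)C)(C(C)C)C(C)C)CCC)=C1CCC(=O)OCC | intermediate
15 | (8aR)-5-[(5R)-5-(triisopropylsilyloxy)octyl]-3,4,6,7,8,8a-hexahydroquinolin-2(1H)-one | O=C1CCC2=C(CCCC[C@H](O[Si](C(C)C)(C(C)C)C(C)C)CCC)CCC[C@H]2N1 | intermediate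
16 | (4aS,5S,8aR)-5-[(5R)-5-(triisopropylsilyloxy)octyl]octahydroquinolin-2(1H)-one | O=C1CC[C@H]2[C@@H](CCCC[C@H](O[Si](C(C)C)(C(C)C)C(C)C)CCC)CCC[C@H]2N1 | intermediate
17 | tert-butyl (4aS,5S,8aR)-2-oxo-5-[(5R)-5-(triisopropylsilyloxy)octyl]octahydroquinoline-1(2H)-carboxylate | O=C1CC[C@H]2[C@@H](CCCC[C@H](O[Si](C(C)C)(C(C)C)C(C)C)CCC)CCC[C@H]2N1C(=O)OC(C)(C)C | intermediate
18 | sodium enolate of 17 (sodium (4aS,5S,8aR)-1-(tert-butoxycarbonyl)-5-[(5R)-5-(triisopropylsilyloxy)octyl]-1,4,4a,5,6,7,8,8a-octahydroquinolin-2-olate) | [Na+].[O-]C1=CC[C@H]2[C@@H](CCCC[C@H](O[Si](C(C)C)(C(C)C)C(C)C)CCC)CCC[C@H]2N1C(=O)OC(C)(C)C | intermediate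
19 | tert-butyl (3R,4aS,5S,8aR)-3-hydroxy-2-oxo-5-[(5R)-5-(triisopropylsilyloxy)octyl]octahydroquinoline-1(2H)-carboxylate | O[C@@H]1C[C@H]2[C@@H](CCCC[C@H](O[Si](C(C)C)(C(C)C)C(C)C)CCC)CCC[C@H]2N(C(=O)OC(C)(C)C)C1=O | intermediate
20 | tert-butyl (3R,4aS,5S,8aR)-2-oxo-3-(triethylsilyloxy)-5-[(5R)-5-(triisopropylsilyloxy)octyl]octahydroquinoline-1(2H)-carboxylate | CC[Si](CC)(CC)O[C@@H]1C[C@H]2[C@@H](CCCC[C@H](O[Si](C(C)C)(C(C)C)C(C)C)CCC)CCC[C@H]2N(C(=O)OC(C)(C)C)C1=O | intermediate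
21 | tert-butyl N-{(1R,2S,3S)-2-[(2R)-3-oxo-2-(triethylsilyloxy)butyl]-3-[(5R)-5-(triisopropylsilyloxy)octyl]cyclohexyl}carbamate | CC[Si](CC)(CC)O[C@@H](C(C)=O)C[C@H]1[C@@H](CCCC[C@H](O[Si](C(C)C)(C(C)C)C(C)C)CCC)CCC[C@H]1NC(=O)OC(C)(C)C | intermediate
22 | (3R,4aS,5S,8aR)-1-(tert-butoxycarbonyl)-2-methyl-3-(triethylsilyloxy)-5-[(5R)-5-(triisopropylsilyloxy)octyl]-3,4,4a,5,6,7,8,8a-octahydroquinolin-1-ium | CC[Si](CC)(CC)O[C@@H]1C[C@H]2[C@@H](CCCC[C@H](O[Si](C(C)C)(C(C)C)C(C)C)CCC)CCC[C@H]2[N+](C(=O)OC(C)(C)C)=C1C | intermediate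
23 | tert-butyl (2R,3R,4aS,5S,8aR)-2-methyl-3-(triethylsilyloxy)-5-[(5R)-5-(triisopropylsilyloxy)octyl]octahydroquinoline-1(2H)-carboxylate | CC[Si](CC)(CC)O[C@@H]1C[C@H]2[C@@H](CCCC[C@H](O[Si](C(C)C)(C(C)C)C(C)C)CCC)CCC[C@H]2N(C(=O)OC(C)(C)C)[C@@H]1C | intermediate
24 | tert-butyl (2R,3R,4aS,5S,8aR)-3-hydroxy-2-methyl-5-[(5R)-5-(triisopropylsilyloxy)octyl]octahydroquinoline-1(2H)-carboxylate | O[C@@H]1C[C@H]2[C@@H](CCCC[C@H](O[Si](C(C)C)(C(C)C)C(C)C)CCC)CCC[C@H]2N(C(=O)OC(C)(C)C)[C@@H]1C | intermediate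
25 | (E)-hex-2-enal | CCC/C=C/C=O | starting material
26 | malonic acid | OC(=O)CC(=O)O | starting material
27 | (2E,4E)-octa-2,4-dienoic acid | CCC/C=C/C=C/C(=O)O | intermediate
28 | (2E,4E)-octa-2,4-dienoic 2,4,6-trichlorobenzoic anhydride | CCC/C=C/C=C/C(=O)OC(=O)c1c(Cl)cc(Cl)cc1Cl | intermediate
29 | tert-butyl (2R,3R,4aS,5S,8aR)-2-methyl-3-[(2E,4E)-octa-2,4-dienoyloxy]-5-[(5R)-5-(triisopropylsilyloxy)octyl]octahydroquinoline-1(2H)-carboxylate | CCC/C=C/C=C/C(=O)O[C@@H]1C[C@H]2[C@@H](CCCC[C@H](O[Si](C(C)C)(C(C)C)C(C)C)CCC)CCC[C@H]2N(C(=O)OC(C)(C)C)[C@@H]1C | intermediate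
30 | tert-butyl (2R,3R,4aS,5S,8aR)-5-[(5R)-5-hydroxyoctyl]-2-methyl-3-[(2E,4E)-octa-2,4-dienoyloxy]octahydroquinoline-1(2H)-carboxylate | CCC/C=C/C=C/C(=O)O[C@@H]1C[C@H]2[C@@H](CCCC[C@H](O)CCC)CCC[C@H]2N(C(=O)OC(C)(C)C)[C@@H]1C | intermediate
31 | (2R,3R,4aS,5S,8aR)-5-[(5R)-5-hydroxyoctyl]-2-methyldecahydroquinolin-3-yl (2E,4E)-octa-2,4-dienoate | CCC/C=C/C=C/C(=O)O[C@@H]1C[C@H]2[C@@H](CCCC[C@H](O)CCC)CCC[C@H]2N[C@@H]1C | target

**Step count and risks**

Total step count: 19. Longest linear sequence: 16 steps (steps 3 to 15 and 17 to 19 from cyclohexane-1,3-dione and ethyl acrylate; the branch from 1 through steps 1, 2, 5 to 15 and 17 to 19 is equally long).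

The three steps most likely to fail:

Step 6 (together with the reduction that follows it). The tetrasubstituted, α-branched enone may condense slowly with the sulfinamide, and the hydride reduction may be poorly selective or of the opposite sense. The fallback sets out from enone 10. Corey–Bakshi–Shibata reduction with (R)-2-methyl-CBS-oxazaborolidine and BH3·SMe2 in toluene at −30 °C (alkenyl carbon as the large group) gives ethyl 3-{(6S)-6-hydroxy-2-[(5R)-5-(triisopropylsilyloxy)octyl]cyclohex-1-en-1-yl}propanoate F1. Mitsunobu substitution with phthalimide (PPh3, DIAD, THF) inverts this centre and gives ethyl 3-{(6R)-6-(1,3-dioxoisoindolin-2-yl)-2-[(5R)-5-(triisopropylsilyloxy)octyl]cyclohex-1-en-1-yl}propanoate F2. Hydrazine hydrate in hot ethanol releases ethyl 3-{(6R)-6-amino-2-[(5R)-5-(triisopropylsilyloxy)octyl]cyclohex-1-en-1-yl}propanoate F3, which closes onto its ester on continued heating and so comes back to the route at lactam 15.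

Step 9. The tetrasubstituted alkene may hydrogenate slowly, migrate, or give some trans-fused lactam. The fallback sets out from amine hydrochloride 14 (the crude salt of step 8 before the Et3N/toluene stage) and moves the hydrogenation to a monocyclic substrate. Boc2O and Et3N in CH2Cl2 give ethyl 3-{(6R)-6-[(tert-butoxycarbonyl)amino]-2-[(5R)-5-(triisopropylsilyloxy)octyl]cyclohex-1-en-1-yl}propanoate F4, in which A(1,2) strain with the C4 methylene holds the carbamate pseudoaxial and blocks one face. Hydrogenation (H2, PtO2, AcOH) from the open face gives the all-cis ethyl 3-{(1S,2R,6S)-2-[(tert-butoxycarbonyl)amino]-6-[(5R)-5-(triisopropylsilyloxy)octyl]cyclohexyl}propanoate F5. HCl in dioxane gives ethyl 3-{(1S,2R,6S)-2-amino-6-[(5R)-5-(triisopropylsilyloxy)octyl]cyclohexyl}propanoate hydrochloride F6, and Et3N in hot toluene closes the lactam, which comes back to the route at 16.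

Step 14. The Lewis acid may strip the triethylsilyl or Boc group, or the reduction may be unselective at C2. The fallback sets out from keto carbamate 21 and reduces a free cyclic imine instead of the N-acyliminium ion. TMSOTf and 2,6-lutidine in CH2Cl2, then MeOH, remove the Boc group with both silyl ethers intact and give (3R)-4-{(1S,2R,6S)-2-amino-6-[(5R)-5-(triisopropylsilyloxy)octyl]cyclohexyl}-3-(triethylsilyloxy)butan-2-one F7. This condenses spontaneously to (3R,4aS,5S,8aR)-2-methyl-3-(triethylsilyloxy)-5-[(5R)-5-(triisopropylsilyloxy)octyl]-3,4,4a,5,6,7,8,8a-octahydroquinoline F8. NaBH4 in MeOH at −40 °C, adding axially anti to the pseudoaxial silyloxy group, gives (2R,3R,4aS,5S,8aR)-2-methyl-3-(triethylsilyloxy)-5-[(5R)-5-(triisopropylsilyloxy)octyl]decahydroquinoline F9, and Boc2O with Et3N comes back to the route at 23.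

Further compounds
F1 | step 6 | ethyl 3-{(6S)-6-hydroxy-2-[(5R)-5-(triisopropylsilyloxy)octyl]cyclohex-1-en-1-yl}propanoate | O[C@H]1CCCC(CCCC[C@H](O[Si](C(C)C)(C(C)C)C(C)C)CCC)=C1CCC(=O)OCC
F2 | step 6 | ethyl 3-{(6R)-6-(1,3-dioxoisoindolin-2-yl)-2-[(5R)-5-(triisopropylsilyloxy)octyl]cyclohex-1-en-1-yl}propanoate | O=C1c2ccccc2C(=O)N1[C@@H]3CCCC(CCCC[C@H](O[Si](C(C)C)(C(C)C)C(C)C)CCC)=C3CCC(=O)OCC
F3 | step 6 | ethyl 3-{(6R)-6-amino-2-[(5R)-5-(triisopropylsilyloxy)octyl]cyclohex-1-en-1-yl}propanoate | N[C@@H]1CCCC(CCCC[C@H](O[Si](C(C)C)(C(C)C)C(C)C)CCC)=C1CCC(=O)OCC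
F4 | step 9 | ethyl 3-{(6R)-6-[(tert-butoxycarbonyl)amino]-2-[(5R)-5-(triisopropylsilyloxy)octyl]cyclohex-1-en-1-yl}propanoate | CC(C)(C)OC(=O)N[C@@H]1CCCC(CCCC[C@H](O[Si](C(C)C)(C(C)C)C(C)C)CCC)=C1CCC(=O)OCC
F5 | step 9 | ethyl 3-{(1S,2R,6S)-2-[(tert-butoxycarbonyl)amino]-6-[(5R)-5-(triisopropylsilyloxy)octyl]cyclohexyl}propanoate | CCOC(=O)CC[C@H]1[C@@H](CCCC[C@H](O[Si](C(C)C)(C(C)C)C(C)C)CCC)CCC[C@H]1NC(=O)OC(C)(C)C
F6 | step 9 | ethyl 3-{(1S,2R,6S)-2-amino-6-[(5R)-5-(triisopropylsilyloxy)octyl]cyclohexyl}propanoate hydrochloride | Cl.CCOC(=O)CC[C@H]1[C@@H](CCCC[C@H](O[Si](C(C)C)(C(C)C)C(C)C)CCC)CCC[C@H]1N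
F7 | step 14 | (3R)-4-{(1S,2R,6S)-2-amino-6-[(5R)-5-(triisopropylsilyloxy)octyl]cyclohexyl}-3-(triethylsilyloxy)butan-2-one | CC[Si](CC)(CC)O[C@@H](C(C)=O)C[C@H]1[C@@H](CCCC[C@H](O[Si](C(C)C)(C(C)C)C(C)C)CCC)CCC[C@H]1N
F8 | step 14 | (3R,4aS,5S,8aR)-2-methyl-3-(triethylsilyloxy)-5-[(5R)-5-(triisopropylsilyloxy)octyl]-3,4,4a,5,6,7,8,8a-octahydroquinoline | CC[Si](CC)(CC)O[C@@H]1C[C@H]2[C@@H](CCCC[C@H](O[Si](C(C)C)(C(C)C)C(C)C)CCC)CCC[C@H]2N=C1C
F9 | step 14 | (2R,3R,4aS,5S,8aR)-2-methyl-3-(triethylsilyloxy)-5-[(5R)-5-(triisopropylsilyloxy)octyl]decahydroquinoline | CC[Si](CC)(CC)O[C@@H]1C[C@H]2[C@@H](CCCC[C@H](O[Si](C(C)C)(C(C)C)C(C)C)CCC)CCC[C@H]2N[C@@H]1C
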